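Start with the bill.

Ja 5.0 mM; Jb 6.00 mM; Jd 0.500 mM; time 4.0 min

    Ja + Je → Jf + Jg (k1 = 58.0 M⁻¹ s⁻¹)
    Je + Jf ⇌ Jb, settled at all times (K2 = 3.0 × 10⁵ M⁻¹)
    Jf + Jc ⇌ Jh (K3 = 45700 M⁻¹, k3 = 157 M⁻¹ s⁻¹)
    Ja + Jd → Jj (k4 = 67.9 M⁻¹ s⁻¹)
    Ja + Jf → Jk (k5 = 6.47 M⁻¹ s⁻¹)

1. the concentration of Jc at which the part of the Ja that has reacted at 4.0 min is just 90%, in mM

Jd has less charged than Ja, so take it that Jd spends itself on Ja and that the rest of the wanted turnover passes through Je. Each such Ja pulls one Je out of Jb and makes one more Jf, so two Jf appear, and you need a Jc for each. That gives 8.00 mM: the base bill, twice the Ja that has to pass through Je.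

The bill says what is enough on paper, not what is enough in 4.0 min. With both balances holding, Ja's pseudo-first-order rate constant is k1·(K3/K2)·c(Jc)·c(Jb)/c(Jh). Early it is high: the half-life of Je by the first step alone, beside the charged Ja, is 2.4 s. Then c(Jb) falls by a factor 3.00 to 2.00 mM, c(Jh) climbs towards the bill, and c(Jc) sinks to whatever you charged above the bill. Suppose the end rate held through the whole run. Ja would then need a spare of 4.14 mM. At that spare the balance with Jc has a half-life near 1.07 s, far shorter than the run. I expect the real rate to run above the end rate earlier, so I look for the answer between the bill and 12.1 mM, and I commit to the middle, 10.1 mM.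

The forecast gave 6.5 mM, range 5.7 mM to 7.4 mM, below my figure, holding that “the reaction stalls once Jc is used up”. The simulation gives 10.4 mM, which is 2.40 mM above the bill.

In that flask, by 0.400 min the step of Ja with Jd has 99.8% of its turnover behind it, while 35.1% of the Ja is used and 75.7% of the Jc is still free. By 2.00 min, 76.3% of the Ja is used and 39.0% of the Jc is free, and by 12.0 min 99.0% of the Ja is used. With a quarter more Jc, 13.0 mM, a second flask reaches 93.7%; the bill for that turnover is 8.37 mM, less than that flask's charge.

The numbers of this flask are those of an exercise; no experiment stands behind them.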